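The seven-membered ring is cut at its two aryl–alkyl bonds: ring C (the mono-oxygenated ring) to the ring CH2, and catechol ring B to the methine shared with the dihydrophenanthrene. This leaves a 1-bromo-10-methoxy-9,10-dihydrophenanthrene (rings A and C) and the symmetric 1,1-bis(3,4-dimethoxyphenyl)ethene (rings B and D). One flask joins them across the peri carbons C1 and C10: a Mizoroki–Heck reaction at the bromide, then ionisation of the benzylic ether to a cation, stabilised by the para oxygen of ring C, that ring B captures. Rings B and D being identical, alkene geometry is irrelevant. The cycloheptene is resolved and hydrogenated from its convex face, which sets the second methine.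

Key step: step 4

Labels used below: ring A = the 1,3-dioxygenated ring of the dihydrophenanthrene; ring C = its mono-oxygenated ring; ring B = the catechol ring inside the seven-membered ring; ring D = the pendant catechol ring; Ca = CH2 of the dihydrophenanthrene; Cb = the CH bonded to ring B; Cc = the carbon bearing ring D; Cd = the carbon between Cc and ring C.

Assumption: 1, 2 and 7 are taken as purchasable; if not, 1 would come from formylation of 3,5-dibromoanisole and the Grignard reagents from the corresponding halides and magnesium.

Step 1
Reactants: 1 2,6-dibromo-4-methoxybenzaldehyde; 2 (3,5-dimethoxybenzyl)magnesium chloride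
Product: 4 1,3-dibromo-5-methoxy-2-[1-methoxy-2-(3,5-dimethoxyphenyl)ethyl]benzene (racemic), via magnesium alkoxide 3 (not isolated)
Conditions: THF, −78 °C to 0 °C; then MeOTf, 0 °C to rt
Reagents that add atoms: methyl trifluoromethanesulfonate, COS(=O)(=O)C(F)(F)F
Why: Grignard 1,2-addition to the aldehyde should give the chloromagnesium alkoxide, which methyl triflate O-methylates in the same flask; the carbinol carbon forms as a racemate and is ionised again in step 4, so its configuration is immaterial.

Step 2
Reactants: 4 1,3-dibromo-5-methoxy-2-[1-methoxy-2-(3,5-dimethoxyphenyl)ethyl]benzene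
Product: 5 1-bromo-3,5,7,10-tetramethoxy-9,10-dihydrophenanthrene (racemic)
Conditions: Pd(OAc)2 (5 mol%), PCy3·HBF4 (10 mol%), K2CO3, t-BuCO2H (30 mol%), DMA, 110 °C
Reagents that add atoms: none
Why: Palladium-catalysed intramolecular direct C–H arylation (carboxylate-assisted concerted metalation–deprotonation) should close the six-membered ring; the two C–Br bonds of 4 and the two ortho C–H bonds of the dimethoxyphenyl ring are pairwise equivalent, so one regioisomer results and one bromide is left for step 4.

Step 3
Reactants: 6 1-(3,4-dimethoxyphenyl)ethanone; 7 (3,4-dimethoxyphenyl)magnesium bromide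
Product: 9 1,1-bis(3,4-dimethoxyphenyl)ethene, via tertiary carbinol 8 (not isolated)
Conditions: THF, 0 °C to rt; aq NH4Cl; then TsOH·H2O (5 mol%), toluene, 80 °C
Reagents that add atoms: none
Why: Grignard addition to the ketone followed by acid-catalysed E1 dehydration of the bis-benzylic tertiary carbinol should give the 1,1-diarylethene, which has no stereo-element.

Step 4
Reactants: 5 1-bromo-3,5,7,10-tetramethoxy-9,10-dihydrophenanthrene; 9 1,1-bis(3,4-dimethoxyphenyl)ethene
Product: 11 racemic annulated cycloheptene (heptamethyl ether of the target skeleton bearing a Cc=Cd double bond), via triarylethene 10 (not isolated)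
Conditions: Pd(OAc)2 (5 mol%), P(t-Bu)3·HBF4 (10 mol%), Cy2NMe, toluene, 100 °C; then CH2Cl2, 2,6-di-tert-butyl-4-methylpyridine, TMSOTf, −78 °C to 0 °C
Reagents that add atoms: none
Why: Stage one is a Mizoroki–Heck reaction: oxidative addition of zerovalent palladium into the C–Br bond of 5, syn-carbopalladation of 9 at its CH2 terminus and syn-β-hydride elimination should give triarylethene 10, in which one of the two identical dimethoxyphenyl rings is necessarily cis to the dihydrophenanthrene. Stage two is an SN1 Friedel–Crafts alkylation: TMSOTf ionises the benzylic methyl ether at C10 to a cation stabilised by the para-methoxy group of ring C, and the cis dimethoxyphenyl ring (ring B) attacks it through its carbon para to a methoxy group, a 7-exo-trig closure of the seven-membered ring, while the hindered pyridine takes up the released proton so that the basic triarylethene is never protonated. The closest known reactions are Heck arylations of 1,1-diarylethenes and Lewis-acid cyclisations of stilbenoid benzylic cations onto dimethoxyarenes. The new methine stereocentre Cb has no controlling element and forms as a racemate, which step 5 separates. The step needs ring closure to outrun loss of the neighbouring Ca proton (aromatisation to the phenanthrene), which the proton-poor medium and the peri pre-organisation of cation and arene should favour, and needs attack para rather than ortho to methoxy, which both sterics and electronics favour.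

Step 5
Reactants: 11 racemic annulated cycloheptene
Product: 12 (R)-enantiomer of 11 (R at Cb)
Conditions: preparative SFC, amylose tris(3,5-dimethylphenylcarbamate) stationary phase, CO2/MeOH
Reagents that add atoms: none
Why: The enantiomers of 11 are configurationally stable (the only stereocentre is the sp3 methine Cb) and should separate on a chiral stationary phase; the (R)-enantiomer is carried on.

Step 6
Reactants: 12 (R)-enantiomer of 11
Product: 13 (Cb-R,Cc-S)-heptamethyl ether of the target
Conditions: H2 (4 bar), 10% Pd/C, EtOAc/EtOH, rt
Reagents that add atoms: none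
Why: Heterogeneous syn-hydrogenation of the trisubstituted aryl-conjugated double bond: in the boat-shaped dibenzocycloheptene, rings B and C close off the concave face, so both hydrogens should arrive on the convex face that already holds the axial hydrogen of Cb, which makes the hydrogens at Cb and Cc cis and Cc (S).

Step 7
Reactants: 13 (Cb-R,Cc-S)-heptamethyl ether of the target
Product: 14 CNP0306974.1
Conditions: BBr3 (excess), CH2Cl2, −78 °C to rt; then MeOH, H2O, 0 °C
Reagents that add atoms: none
Why: BBr3 coordinates each aryl methyl ether and bromide removes the methyl group (SN2), which should free all seven phenols on aqueous work-up without touching the two benzylic stereocentres.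

Compound list
1 | 2,6-dibromo-4-methoxybenzaldehyde | COc1cc(Br)c(C=O)c(Br)c1 | starting material
2 | (3,5-dimethoxybenzyl)magnesium chloride | COc1cc(C[Mg]Cl)cc(OC)c1 | starting material
3 | chloromagnesium 1-(2,6-dibromo-4-methoxyphenyl)-2-(3,5-dimethoxyphenyl)ethanolate (racemic, not isolated) | COc1cc(Br)c(C(O[Mg]Cl)Cc2cc(OC)cc(OC)c2)c(Br)c1 | intermediate
4 | 1,3-dibromo-5-methoxy-2-[1-methoxy-2-(3,5-dimethoxyphenyl)ethyl]benzene (racemic) | COc1cc(Br)c(C(OC)Cc2cc(OC)cc(OC)c2)c(Br)c1 | intermediate
5 | 1-bromo-3,5,7,10-tetramethoxy-9,10-dihydrophenanthrene (racemic) | COc1cc(Br)c2c(c1)-c1c(OC)cc(OC)cc1CC2OC | intermediate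
6 | 1-(3,4-dimethoxyphenyl)ethanone | CC(=O)c1ccc(OC)c(OC)c1 | starting material
7 | (3,4-dimethoxyphenyl)magnesium bromide | COc1ccc([Mg]Br)cc1OC | starting material
8 | 1,1-bis(3,4-dimethoxyphenyl)ethan-1-ol (not isolated) | CC(O)(c1ccc(OC)c(OC)c1)c1ccc(OC)c(OC)c1 | intermediate
9 | 1,1-bis(3,4-dimethoxyphenyl)ethene | C=C(c1ccc(OC)c(OC)c1)c1ccc(OC)c(OC)c1 | intermediate
10 | 1-[2,2-bis(3,4-dimethoxyphenyl)ethenyl]-3,5,7,10-tetramethoxy-9,10-dihydrophenanthrene (racemic, not isolated) | COc1cc(C=C(c2ccc(OC)c(OC)c2)c2ccc(OC)c(OC)c2)c2c(c1)-c1c(OC)cc(OC)cc1CC2OC | intermediate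
11 | racemic annulated cycloheptene: the 3,5,7-trimethoxy-9,10-dihydrophenanthrene bridged from C1 to C10 by –CH=C(3,4-dimethoxyphenyl)–(4,5-dimethoxy-1,2-phenylene)–, the phenylene being bonded to C10 | COc1cc(OC)c2c(c1)CC1c3cc(OC)c(OC)cc3C(c3ccc(OC)c(OC)c3)=Cc3cc(OC)cc-2c31 | intermediate
12 | (R)-enantiomer of 11 (R at Cb) | COc1cc(OC)c2c(c1)C[C@@H]1c3cc(OC)c(OC)cc3C(c3ccc(OC)c(OC)c3)=Cc3cc(OC)cc-2c31 | intermediate
13 | (Cb-R,Cc-S)-heptamethyl ether of the target, hydrogens at Cb and Cc cis | COc1cc(OC)c2c(c1)C[C@@H]1c3cc(OC)c(OC)cc3[C@H](c3ccc(OC)c(OC)c3)Cc3cc(OC)cc-2c31 | intermediate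
14 | CNP0306974.1, the (Cb-R,Cc-S)-heptaol | Oc1cc(O)c2c(c1)C[C@@H]1c3cc(O)c(O)cc3[C@H](c3ccc(O)c(O)c3)Cc3cc(O)cc-2c31 | target

Total step count: 7. Longest linear sequence: 6 steps (steps 1, 2, 4, 5, 6, 7).

Steps most likely to fail

Step 4. After ionisation, the benzylic cation may lose the neighbouring Ca proton and aromatise to the phenanthrene faster than ring B closes the seven-membered ring. The fallback sets out from 10 and comes back at 11. The Heck stage would be run alone and 10 isolated. TsOH in warm toluene would then eliminate methanol to give 1-[2,2-bis(3,4-dimethoxyphenyl)ethenyl]-3,5,7-trimethoxyphenanthrene F1. F1 would be cyclised under reversible Brønsted-acid conditions (TfOH, (CF3)2CHOH/CH2Cl2, 0 °C). Protonation of the 9,10-bond at the carbon next to ring A regenerates the same para-methoxy-stabilised cation repeatedly until ring B has captured it, which should return racemic 11.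

Step 2. The second C–Br bond may be consumed by reduction or intermolecular arylation, or the cyclisation may stall at the hindered C–H between the methoxy group and the benzylic carbon. The fallback builds the tricycle photochemically at the phenanthrene oxidation level; it sets out from 9 together with two purchased compounds and comes back at 11. Horner–Wadsworth–Emmons olefination of 2-bromo-4-methoxybenzaldehyde with diethyl (3,5-dimethoxybenzyl)phosphonate (KOt-Bu, THF) should give (E)-2-bromo-1-[2-(3,5-dimethoxyphenyl)ethenyl]-4-methoxybenzene F2. Oxidative Mallory photocyclisation (hν, I2, methyloxirane, toluene) onto the free ortho carbon should give 1-bromo-3,5,7-trimethoxyphenanthrene F3. The Heck reaction of step 4 with 9 would then give 1-[2,2-bis(3,4-dimethoxyphenyl)ethenyl]-3,5,7-trimethoxyphenanthrene F1, and the acid closure described for step 4 should return racemic 11.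

Step 7. Under the strongly Lewis-acidic conditions the bond between ring B and Cb may ionise (retro-Friedel–Crafts cleavage), or the electron-rich polyphenol may oxidise during work-up. The fallback runs from 13 to 14 by nucleophilic demethylation with NaSEt in DMF at 130 °C under argon: thiolate SN2 attack at the methyl groups in a basic, non-ionising medium, followed by acidification. It makes no new compound.

Further compounds
F1 | step 4 | 1-[2,2-bis(3,4-dimethoxyphenyl)ethenyl]-3,5,7-trimethoxyphenanthrene | COc1cc(C=C(c2ccc(OC)c(OC)c2)c2ccc(OC)c(OC)c2)c2ccc3cc(OC)cc(OC)c3c2c1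
F2 | step 2 | (E)-2-bromo-1-[2-(3,5-dimethoxyphenyl)ethenyl]-4-methoxybenzene | COc1ccc(/C=C/c2cc(OC)cc(OC)c2)c(Br)c1
F3 | step 2 | 1-bromo-3,5,7-trimethoxyphenanthrene | COc1cc(Br)c2ccc3cc(OC)cc(OC)c3c2c1
F0 | step 7 | none | none
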